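4 questions stand here, and they hang on one ratio of rates, so I follow the rates.

| flask | starting material | partner | protic impurity | remark | time |
|---|---|---|---|---|---|
| Wednesday's | 20 mM | 22 mM | 14 mM | run made earlier |  |
| midnight | 20 mM | 22.0 mM | 20.0 mM |  | 2.0 min |
| dawn | 20 mM | 22.0 mM | 26.0 mM |  | 2.0 min |

Wednesday's run (percent of the starting material charged)

| time / s | product / % | starting material / % |
|---|---|---|
| 10.0 | 0.6 | 74.7 |
| 15.0 | 2.6 | 67.2 |
| 30.0 | 7.2 | 44.8 |
| 60.0 | 27.4 | 15.0 |

(readings scatter by 0.5 percentage points)

* which of these there is most of at the end, counted by the starting material in it, midnight (product / starting material)
* which of these there is most of at the end, counted by the starting material in it, dawn (product / starting material)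
* amount of the one of these that there is most of at the end, in percent of the starting material charged, midnight
* amount of the one of these that there is most of at the end, in percent of the starting material charged, dawn

- percentages count the starting material that a species holds: one idle adduct counts as two
- product is meant together with its idle adduct
- the numbers in the tables scatter by 0.5 percentage points (one standard deviation)
- candidate steps: starting material + partner + product -> 2 product; starting material + partner -> product; partner -> decomposed reagent; starting material + protic impurity -> quenched substrate; starting material + product <-> idle adduct
- in an amount of product, one idle adduct counts as one product
- no earlier run changes the charge of protic impurity; that part of a forecast is a guess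

In Wednesday's run the first 10.0 s lose 0.0247 /s of the charge to quench and gain 6.000 × 10⁻⁴ /s as product, a reading close to the scatter, so at the start quench runs far faster. Two things slow quench. Starting material falls, but it stands in both steps and cancels from their ratio. Impurity falls too. Counting as quenched what is neither product nor starting material gives 57.6% by 60.0 s. That count is high, because it also holds the second unit of any idle adduct, which neither column shows. So 2.48 mM is a low figure for what is left of Wednesday's 14 mM of impurity, and the factor 5.65 is a high one; whatever the true factor is, it stays in the ratio.

Product over quenched, the selectivity factor, times the mean impurity 8.24 mM, gives H* = 3.92 mM on this count, a low figure, since the count makes both the selectivity factor and the mean too small. H* is the break-even impurity: the mean impurity at which product and quench take starting material equally fast.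

The mean hides a curve. By the same count, Wednesday's first 30.0 s read 1.38 mM, the next stretch 7.24 mM, so H* climbs as product gathers. Sharing the charge so that product over quenched equals H* over the mean of charged and remaining impurity, I get 24.0% at midnight and 18.0% at dawn.

The forecast names product for both flasks, with 24% (15% to 33%) at midnight and 12% (6% to 20%) at dawn, and warns: “Sensitivity to the seed is large.” Its dawn figure lies below mine.

    starting material + partner + product → 2 product (k = 611 /M²/s)
    starting material + partner → product (k = 0.0360 /M/s)
    partner → decomposed reagent (k = 0.00194 /s)
    starting material + protic impurity → quenched substrate (k = 2.38 /M/s)
    starting material + product ⇌ idle adduct, settled at all times (K = 71.6 /M)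

The flasks give product: 27.3% at midnight, 15.8% at dawn, with starting material at 0.844% and 0.568%. Midnight's own end reads H* = 4.90 mM. For the neighbour with 34 mM of starting material, H* from Wednesday gives 31.8%; that flask stands at 44.3%. Ten times the time adds 0.88 percentage points of product at midnight and under 0.5 point at dawn. Midnight's partner meanwhile falls from 57.6% to 6.98%.

(The numbers in the tables are calculated with constants of no real substance.)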